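**Strategy.** The cyclohexene ring (C1, C10–C14; briarane numbering) is dissected into the two-carbon unit C14=C1 and the diene C10=C11–C12=C13. The design exploits the fact that C2 and C9, the oxygenated carbons flanking the trans ring fusion C1–C10, can be tied as a temporary γ-lactone C2(=O)–O–C9. An ester-tethered intramolecular Diels–Alder reaction of a β-sulfinylmethacrylate, followed in the same flask by sulfoxide syn-elimination, then forms C1–C10 and C13=C14 at once and relays the single bought stereocentre C9 to C10 and quaternary C1. The precursor is an acyclic dienyl ester. The ten-membered ring is closed last by metathesis at C3=C4.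

Key step: step 9

Remark on the chemistry: briarane numbering is used throughout. C1 (quaternary, CH3-15), C2 (OAc), C3=C4, C5(=C16H2), C6 (Cl), C7 (lactone O), C8 (OH), C9 (OAc), C10, C11 (OH, CH3-20), C12 (OAc), C13=C14, C17 (CH3-18), C19 (lactone C=O). Sulfoxide 5 is racemic at sulfur, and this centre is lost in step 9.

Step 1
Reactants: 1 methacrylic acid
Product: 2 2,3-dibromo-2-methylpropanoic acid (racemic)
Conditions: Br2, CH2Cl2, 0 °C to rt
Reagents that add atoms: bromine BrBr
Why: Electrophilic anti-addition of bromine to the alkene (halogenation) should give the vicinal dibromide, whose stereocentre is lost in step 2.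

Step 2
Reactants: 2 2,3-dibromo-2-methylpropanoic acid
Product: 4 (E)-2-methyl-3-(phenylsulfanyl)prop-2-enoic acid, via bromoacrylic acid 3 (not isolated)
Conditions: PhSH, KOH (excess), EtOH, reflux; then aq. HCl
Reagents that add atoms: thiophenol Sc1ccccc1
Why: E2 dehydrobromination gives the (E)-β-bromoacrylate 3, and vinylic substitution by thiolate (conjugate addition–elimination) should proceed with retention to the more stable (E)-vinyl sulfide.

Step 3
Reactants: 4 (E)-2-methyl-3-(phenylsulfanyl)prop-2-enoic acid
Product: 5 (E)-2-methyl-3-(phenylsulfinyl)prop-2-enoic acid (racemic at sulfur)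
Conditions: mCPBA (1.0 equiv), CH2Cl2, −20 °C
Reagents that add atoms: mCPBA O=C(OO)c1cccc(Cl)c1
Why: Sulfide-to-sulfoxide oxidation with one equivalent of peracid at low temperature should stop before the sulfone and leave the electron-poor alkene untouched.

Step 4
Reactants: 6 (R)-2,3-O-isopropylideneglyceraldehyde; 7 2-(triphenylphosphoranylidene)propanal
Product: 8 (2E)-3-[(4S)-2,2-dimethyl-1,3-dioxolan-4-yl]-2-methylprop-2-enal
Conditions: CH2Cl2, rt
Reagents that add atoms: none
Why: Wittig olefination with a stabilised ylide is (E)-selective and non-basic, so the bought stereocentre (future C9) is kept and C10=C11 is formed with C9 cis to CH3-20.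

Step 5
Reactants: 8 enal
Product: 9 (4S)-2,2-dimethyl-4-[(1E)-2-methylbuta-1,3-dien-1-yl]-1,3-dioxolane
Conditions: Ph3PCH3Br, n-BuLi, THF, −78 to 0 °C
Reagents that add atoms: methyltriphenylphosphonium bromide C[P+](c1ccccc1)(c1ccccc1)c1ccccc1.[Br-]
Why: Wittig methylenation attacks the enal carbonyl in a 1,2-fashion and completes the diene C10=C11–C12=C13 without touching C9.

Step 6
Reactants: 9 diene acetonide
Product: 10 (2S,3E)-4-methylhexa-3,5-diene-1,2-diol
Conditions: AcOH–H2O (4:1), 40 °C
Reagents that add atoms: none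
Why: Mild acid-catalysed acetal hydrolysis cleaves only the acetal C–O bonds, so the C9–O bond and its configuration are retained.

Step 7
Reactants: 10 diol
Product: 11 (2S,3E)-1-[(tert-butyldimethylsilyl)oxy]-4-methylhexa-3,5-dien-2-ol
Conditions: TBSCl (1.05 equiv), imidazole, CH2Cl2, 0 °C
Reagents that add atoms: tert-butyldimethylsilyl chloride CC(C)(C)[Si](C)(C)Cl
Why: Sterically controlled silylation takes the primary C8 hydroxyl and leaves the secondary C9 hydroxyl free for the tether.

Step 8
Reactants: 11 dienol; 5 sulfinylacrylic acid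
Product: 12 (2S,3E)-1-[(tert-butyldimethylsilyl)oxy]-4-methylhexa-3,5-dien-2-yl (2E)-2-methyl-3-(phenylsulfinyl)prop-2-enoate (both sulfur epimers)
Conditions: DCC, DMAP (cat.), CH2Cl2, 0 °C to rt
Reagents that add atoms: none
Why: Steglich esterification acylates the C9 hydroxyl at oxygen, so C9 and both alkene geometries are unchanged.

Step 9
Reactants: 12 dienyl β-sulfinylmethacrylate
Product: 14 trans-fused cyclohexadiene γ-lactone (3S,3aS,7aS), via sulfoxide cycloadduct 13 (not isolated)
Conditions: toluene (0.01 M), BHT (cat.), 110 °C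
Reagents that add atoms: none
Why: A thermal concerted suprafacial [4+2] cycloaddition of the (E)-diene C10=C11–C12=C13 to the doubly activated alkene C1=C14 forms C1–C10 and C13–C14 in 13, and the secondary sulfoxide then loses PhSOH by a five-centre syn-elimination that can only take a C13 hydrogen because C1 is quaternary, which turns the new C13–C14 bond into the alkene of 14. The closest known reaction types are the ester-tethered type 1 intramolecular Diels–Alder reaction of pentadienyl acrylates and the use of β-sulfinyl acrylates as alkyne equivalents that build a quaternary carbon next to the new alkene. The six-membered carbocycle closes by the cycloaddition itself, and the five-membered lactone (C1, C2, O, C9, C10) closes in the fused mode imposed by the three-atom tether, the bridged regioisomer being geometrically out of reach. C10 is set by C9, because allylic 1,3-strain with CH3-20 on C11 keeps H9 in the diene plane, so the C9–O bond carries the dienophile to one diene face while CH2OTBS points to the other. C1 is set by the exo orientation of the tether (CH3-15 and the sulfinyl group endo), the only mode compatible with the H9-in-plane rotamer and the one favoured by the (E)-dienophile, which gives the trans fusion with C2 anti to C9 and CH3-15 anti to H10. The step needs exo/endo selectivity, facial selectivity and intra- over intermolecular reaction, which are secured by the C11 methyl group, by C9 and by high dilution.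

Step 10
Reactants: 14 cyclohexadiene lactone
Product: 15 cis-diol lactone (3S,3aS,4S,5R,7aS)
Conditions: OsO4 (cat.), NMO (1.0 equiv), acetone–H2O, 0 °C
Reagents that add atoms: N-methylmorpholine N-oxide C[N+]1([O-])CCOCC1; water O
Why: Upjohn dihydroxylation should add suprafacially to the more electron-rich trisubstituted C11=C12 bond of the diene, on the face opposite to pseudoaxial CH3-15 and the C9 branch, which sets C11 and C12 as the cis-diol in one event and leaves C13=C14.

Step 11
Reactants: 15 diol lactone
Product: 16 lactol (anomers at C2)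
Conditions: i-Bu2AlH (3.5 equiv), CH2Cl2, −78 °C; potassium sodium tartrate work-up
Reagents that add atoms: none
Why: Partial lactone reduction stops at the aluminium hemiacetal at −78 °C, the two free hydroxyls merely consuming reagent as aluminium alkoxides.

Step 12
Reactants: 16 lactol
Product: 17 tetraol (1S,2S,9S,10S,11S,12R) with a C2 vinyl carbinol and a C9 carbinol
Conditions: CH2=CHMgBr (excess), THF, 0 °C to rt
Reagents that add atoms: vinylmagnesium bromide C=C[Mg]Br
Why: Grignard addition to the hydroxy-aldehyde tautomer opens the temporary ring, and the C9 magnesium alkoxide should chelate the C2 carbonyl oxygen and hold it syn to C1–C10, so that vinyl attacks the face flanked by the flat C14–H rather than by CH3-15 and gives (2S).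

Step 13
Reactants: 17 tetraol
Product: 18 2,9,12-triacetate with free tertiary C11 hydroxyl
Conditions: Ac2O, pyridine, DMAP (cat.), CH2Cl2, 0 °C to rt
Reagents that add atoms: acetic anhydride CC(=O)OC(C)=O
Why: DMAP-catalysed acylation takes the three secondary hydroxyls and installs the final acetates, while the hindered tertiary C11 hydroxyl does not react under these conditions.

Step 14
Reactants: 18 silyl ether
Product: 19 primary C8 alcohol
Conditions: HF·pyridine, THF–pyridine, 0 °C
Reagents that add atoms: none
Why: Fluoride-mediated desilylation under non-basic conditions removes the only silyl ether and should suppress 1,2-acetyl migration from O9 to O8.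

Step 15
Reactants: 19 primary alcohol
Product: 20 α-acetoxy aldehyde (C8 aldehyde)
Conditions: Dess–Martin periodinane, CH2Cl2, rt
Reagents that add atoms: none
Why: Dess–Martin oxidation is neutral and fast, so the primary alcohol is oxidised without epimerisation at C9 and the tertiary hydroxyl is inert.

Step 16
Reactants: 21 3-(trimethylsilyl)prop-2-ynal
Product: 22 (E)-(4-iodobut-3-en-1-yn-1-yl)trimethylsilane
Conditions: CHI3, CrCl2, THF, 0 °C
Reagents that add atoms: iodoform IC(I)I
Why: Takai olefination through the geminal dichromium reagent converts the aldehyde into the (E)-vinyl iodide that carries C4–C7.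

Step 17
Reactants: 20 aldehyde; 22 iodoenyne
Product: 23 allylic alcohol (both C8 epimers)
Conditions: CrCl2, NiCl2 (cat.), DMSO–THF, rt
Reagents that add atoms: none
Why: The Nozaki–Hiyama–Kishi reaction forms C7–C8 with retention of the (E)-alkene and is aldehyde-selective, so acetates and the free hydroxyl survive, and the C8 mixture is irrelevant because step 18 removes this centre.

Step 18
Reactants: 23 allylic alcohol
Product: 24 (E)-enynone (C8 ketone)
Conditions: Dess–Martin periodinane, CH2Cl2, rt
Reagents that add atoms: none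
Why: Dess–Martin oxidation converges both C8 epimers to one ketone without isomerising the (E)-alkene or epimerising C9.

Step 19
Reactants: 24 enynone
Product: 25 β-hydroxy phenyl ester (8R,17R)
Conditions: EtCO2Ph, TiCl4, Bu3N, CH2Cl2, −78 °C; then 24, −78 °C
Reagents that add atoms: phenyl propanoate CCC(=O)Oc1ccccc1
Why: In this titanium-mediated direct aldol addition of a phenyl ester to a ketone, the (Z)-trichlorotitanium enolate should add 1,2 through a Zimmerman–Traxler chair with the C9 branch equatorial (CH3-18 and the C8 oxygen syn along the chain C19–C17–C8–C9) and attack the carbonyl face anti to the C9–OAc bond as in the polar Felkin–Anh model, which sets C8 and C17.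

Step 20
Reactants: 25 tertiary allylic alcohol
Product: 26 (6R,7S)-trans-epoxide
Conditions: D-fructose-derived Shi ketone (30 mol %), KHSO5 (as Oxone, 2KHSO5·KHSO4·K2SO4), K2CO3, Bu4NHSO4, MeCN–CH2(OMe)2–aq. Na2B4O7/Na2EDTA buffer, 0 °C
Reagents that add atoms: potassium peroxymonosulfate [K+].[O-]S(=O)(=O)OO
Why: Shi epoxidation of the trans-disubstituted enyne alkene through the spiro transition state is reagent-controlled and should give the (6R,7S)-epoxide, while the monosubstituted allylic-acetate vinyl group and the cis C13=C14 alkene are poor substrates for this dioxirane.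

Step 21
Reactants: 26 epoxide
Product: 28 chloro γ-lactone (6S,7R,8R,17R), via chlorohydrin 27 (not isolated)
Conditions: LiCl, AcOH, THF, rt; then CSA (cat.), CH2Cl2, rt
Reagents that add atoms: lithium chloride [Li+].[Cl-]
Why: Acid-assisted SN2 opening of the epoxide by chloride should occur at propargylic C6 (C7 is neopentylic) with inversion to the (6S)-chloride and retention of the C7–O bond, and the freed C7 hydroxyl then displaces phenol in an acid-catalysed 5-exo-trig lactonisation.

Step 22
Reactants: 28 silylalkyne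
Product: 29 terminal alkyne
Conditions: Bu4NF, AcOH, THF, 0 °C
Reagents that add atoms: none
Why: Buffered fluoride protodesilylation cleaves the alkynyl C–Si bond while the buffer protects acetates, lactone and the propargylic chloride from base.

Step 23
Reactants: 29 terminal alkyne
Product: 30 2-substituted buta-1,3-diene (C5(=C16H2)–C4H=CH2)
Conditions: second-generation Grubbs catalyst (cat.), ethene (1 atm), CH2Cl2, rt
Reagents that add atoms: ethene C=C
Why: Cross enyne metathesis with ethene converts the alkyne into the conjugated diene, delivers C16 to C5, and is driven by diene formation, while metathesis of the C3 vinyl group with ethene is degenerate.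

Step 24
Reactants: 30 triene
Product: 31 CNP0285654.2 (1S,2S,3Z,6S,7R,8R,9S,10S,11S,12R,17R)
Conditions: second-generation Hoveyda–Grubbs catalyst (cat.), toluene (0.5 mM), 80 °C, argon sparge
Reagents that add atoms: none
Why: Ring-closing metathesis between the C3 vinyl group and the terminal C4 alkene of the diene closes the ten-membered ring with loss of ethene, and the reversible reaction should settle on the (3Z)-alkene, the less strained geometry in a cyclodecene.

**Compound list**
1 | methacrylic acid | C=C(C)C(=O)O | starting material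
2 | 2,3-dibromo-2-methylpropanoic acid (racemic) | OC(=O)C(C)(Br)CBr | intermediate
3 | (E)-3-bromo-2-methylprop-2-enoic acid | OC(=O)/C(C)=C/Br | intermediate
4 | (E)-2-methyl-3-(phenylsulfanyl)prop-2-enoic acid | OC(=O)/C(C)=C/Sc1ccccc1 | intermediate
5 | (E)-2-methyl-3-(phenylsulfinyl)prop-2-enoic acid (racemic at S) | OC(=O)/C(C)=C/S(=O)c1ccccc1 | intermediate
6 | (R)-2,3-O-isopropylideneglyceraldehyde | O=C[C@H]1COC(C)(C)O1 | starting material
7 | 2-(triphenylphosphoranylidene)propanal | CC(C=O)=P(c1ccccc1)(c1ccccc1)c1ccccc1 | starting material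
8 | (2E)-3-[(4S)-2,2-dimethyl-1,3-dioxolan-4-yl]-2-methylprop-2-enal | O=C/C(C)=C/[C@H]1COC(C)(C)O1 | intermediate
9 | (4S)-2,2-dimethyl-4-[(1E)-2-methylbuta-1,3-dien-1-yl]-1,3-dioxolane | C=C/C(C)=C/[C@H]1COC(C)(C)O1 | intermediate
10 | (2S,3E)-4-methylhexa-3,5-diene-1,2-diol | C=C/C(C)=C/[C@H](O)CO | intermediate
11 | (2S,3E)-1-[(tert-butyldimethylsilyl)oxy]-4-methylhexa-3,5-dien-2-ol | C=C/C(C)=C/[C@H](O)CO[Si](C)(C)C(C)(C)C | intermediate
12 | ester of 11 with 5 (9S; both alkenes E; sulfur epimers) | C=C/C(C)=C/[C@H](OC(=O)/C(C)=C/S(=O)c1ccccc1)CO[Si](C)(C)C(C)(C)C | intermediate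
13 | (3S,3aS,7R,7aS)-3-(TBSOCH2)-4,7a-dimethyl-7-(phenylsulfinyl)-3a,6,7,7a-tetrahydro-2-benzofuran-1(3H)-one | O=C1[C@@]2(C)[C@H](S(=O)c3ccccc3)CC=C(C)[C@@H]2[C@@H](CO[Si](C)(C)C(C)(C)C)O1 | intermediate
14 | (3S,3aS,7aS)-3-(TBSOCH2)-4,7a-dimethyl-3a,7a-dihydro-2-benzofuran-1(3H)-one | O=C1[C@@]2(C)C=CC=C(C)[C@@H]2[C@@H](CO[Si](C)(C)C(C)(C)C)O1 | intermediate
15 | (3S,3aS,4S,5R,7aS)-3-(TBSOCH2)-4,5-dihydroxy-4,7a-dimethyl-3a,4,5,7a-tetrahydro-2-benzofuran-1(3H)-one | O=C1[C@@]2(C)C=C[C@@H](O)[C@@](C)(O)[C@@H]2[C@@H](CO[Si](C)(C)C(C)(C)C)O1 | intermediate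
16 | lactol of 15 (anomers at C2) | OC1[C@@]2(C)C=C[C@@H](O)[C@@](C)(O)[C@@H]2[C@@H](CO[Si](C)(C)C(C)(C)C)O1 | intermediate
17 | cyclohexene tetraol: C1 CH3 and (2S)-CH(OH)CH=CH2, C10 (9S)-CH(OH)CH2OTBS, C11 OH/CH3, C12 OH | C=C[C@H](O)[C@@]1(C)C=C[C@@H](O)[C@@](C)(O)[C@@H]1[C@H](O)CO[Si](C)(C)C(C)(C)C | intermediate
18 | 2,9,12-triacetate of 17 | C=C[C@H](OC(C)=O)[C@@]1(C)C=C[C@@H](OC(C)=O)[C@@](C)(O)[C@@H]1[C@H](OC(C)=O)CO[Si](C)(C)C(C)(C)C | intermediate
19 | C8 primary alcohol | C=C[C@H](OC(C)=O)[C@@]1(C)C=C[C@@H](OC(C)=O)[C@@](C)(O)[C@@H]1[C@H](OC(C)=O)CO | intermediate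
20 | C8 aldehyde | C=C[C@H](OC(C)=O)[C@@]1(C)C=C[C@@H](OC(C)=O)[C@@](C)(O)[C@@H]1[C@H](OC(C)=O)C=O | intermediate
21 | 3-(trimethylsilyl)prop-2-ynal | O=CC#C[Si](C)(C)C | starting material
22 | (E)-(4-iodobut-3-en-1-yn-1-yl)trimethylsilane | I/C=C/C#C[Si](C)(C)C | intermediate
23 | C8 allylic alcohol, (6E)-enyne, C8 epimers | C=C[C@H](OC(C)=O)[C@@]1(C)C=C[C@@H](OC(C)=O)[C@@](C)(O)[C@@H]1[C@H](OC(C)=O)C(O)/C=C/C#C[Si](C)(C)C | intermediate
24 | C8 ketone, (6E)-enynone | C=C[C@H](OC(C)=O)[C@@]1(C)C=C[C@@H](OC(C)=O)[C@@](C)(O)[C@@H]1[C@H](OC(C)=O)C(=O)/C=C/C#C[Si](C)(C)C | intermediate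
25 | (8R,17R)-β-hydroxy phenyl ester | C=C[C@H](OC(C)=O)[C@@]1(C)C=C[C@@H](OC(C)=O)[C@@](C)(O)[C@@H]1[C@H](OC(C)=O)[C@@](O)(/C=C/C#C[Si](C)(C)C)[C@@H](C)C(=O)Oc1ccccc1 | intermediate
26 | (6R,7S)-epoxide of 25 | C=C[C@H](OC(C)=O)[C@@]1(C)C=C[C@@H](OC(C)=O)[C@@](C)(O)[C@@H]1[C@H](OC(C)=O)[C@@](O)([C@H]2O[C@@H]2C#C[Si](C)(C)C)[C@@H](C)C(=O)Oc1ccccc1 | intermediate
27 | (6S,7R)-chlorohydrin phenyl ester | C=C[C@H](OC(C)=O)[C@@]1(C)C=C[C@@H](OC(C)=O)[C@@](C)(O)[C@@H]1[C@H](OC(C)=O)[C@@](O)([C@@H](O)[C@@H](Cl)C#C[Si](C)(C)C)[C@@H](C)C(=O)Oc1ccccc1 | intermediate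
28 | chloro γ-lactone with silylalkyne | C=C[C@H](OC(C)=O)[C@@]1(C)C=C[C@@H](OC(C)=O)[C@@](C)(O)[C@@H]1[C@H](OC(C)=O)[C@]2(O)[C@@H](C)C(=O)O[C@H]2[C@H](C#C[Si](C)(C)C)Cl | intermediate
29 | chloro γ-lactone with terminal alkyne | C=C[C@H](OC(C)=O)[C@@]1(C)C=C[C@@H](OC(C)=O)[C@@](C)(O)[C@@H]1[C@H](OC(C)=O)[C@]2(O)[C@@H](C)C(=O)O[C@H]2[C@H](C#C)Cl | intermediate
30 | chloro γ-lactone with 2-substituted butadiene | C=C[C@H](OC(C)=O)[C@@]1(C)C=C[C@@H](OC(C)=O)[C@@](C)(O)[C@@H]1[C@H](OC(C)=O)[C@]2(O)[C@@H](C)C(=O)O[C@H]2[C@H](C(=C)C=C)Cl | intermediate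
31 | CNP0285654.2 | C=C1/C=C\[C@H](OC(C)=O)[C@@]2(C)C=C[C@@H](OC(C)=O)[C@@](C)(O)[C@@H]2[C@H](OC(C)=O)[C@]2(O)[C@@H](C)C(=O)O[C@H]2[C@H]1Cl | target

**Total step count:** 24. **Longest linear sequence:** 20 steps (steps 4–15 and 17–24).

**Steps most likely to fail**

Step 9. The exo (trans-fused) mode may lose ground to the endo (cis-fused) mode. The diene or the product may also be consumed by re-addition of sulfenic acid or by oligomerisation at the temperature needed. The fallback sets out from 11 and comes back at 14. Mesaconic acid is mono-esterified with allyl alcohol at its unhindered carboxyl group (TsOH, toluene, water removal) to 4-allyl hydrogen mesaconate F1. Steglich coupling with 11 gives the mixed diester F2. Its fumarate-type dienophile should cycloadd in toluene at 110 °C with the allyl ester endo and the tether exo, to the trans-fused lactone ester F3. Pd(PPh3)4 and morpholine remove the allyl group to give the C14 acid F4. Kochi oxidative decarboxylation (Pb(OAc)4, Cu(OAc)2, pyridine, benzene, 80 °C) turns the C14 carboxyl group into the C13=C14 alkene of 14, independent of the C14 configuration.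

Step 19. Conjugate addition may compete with 1,2-addition, TiCl4 may ionise the allylic acetates, and face selectivity at C8 or syn/anti selectivity at C17 may be low. The fallback sets out from 24 and comes back at 28. A Reformatsky reaction (methyl 2-bromopropanoate, activated zinc, THF) adds a weakly basic and weakly Lewis-acidic zinc enolate 1,2 to the ketone under Felkin–Anh control, giving the methyl ester F5. Shi epoxidation as in step 20 gives the epoxide F6. LiCl/AcOH gives the chlorohydrin F7, and CSA closes the lactone 28. C17 epimers are removed by chromatography at the lactone stage.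

Step 24. Oligomerisation or lack of turnover may prevail, because the C3 vinyl group is neopentylic, the ring is strained, and diene ring-closing metathesis is reversible. The fallback sets out from 29 and comes back at 31. Ring-closing enyne metathesis is run on 29 itself (second-generation Grubbs catalyst, toluene, high dilution, no ethene). The ruthenium methylidene adds to the unhindered alkyne, the resulting C4 vinylcarbene closes onto the C3 vinyl group, and the CH2 of that vinyl group ends up as C16. The irreversible, enthalpically driven enyne bond reorganisation is thus spent on the ring closure itself and not on the earlier cross reaction with ethene.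

**Further compounds**
F1 | step 9 | 4-allyl hydrogen mesaconate | OC(=O)/C(C)=C/C(=O)OCC=C
F2 | step 9 | mixed mesaconate diester of 11 | C=C/C(C)=C/[C@H](OC(=O)/C(C)=C/C(=O)OCC=C)CO[Si](C)(C)C(C)(C)C
F3 | step 9 | trans-fused lactone with C14 allyl ester | O=C1[C@@]2(C)[C@H](C(=O)OCC=C)CC=C(C)[C@@H]2[C@@H](CO[Si](C)(C)C(C)(C)C)O1
F4 | step 9 | trans-fused lactone C14 carboxylic acid | O=C1[C@@]2(C)[C@H](C(=O)O)CC=C(C)[C@@H]2[C@@H](CO[Si](C)(C)C(C)(C)C)O1
F5 | step 19 | (8R,17R)-β-hydroxy methyl ester | C=C[C@H](OC(C)=O)[C@@]1(C)C=C[C@@H](OC(C)=O)[C@@](C)(O)[C@@H]1[C@H](OC(C)=O)[C@@](O)(/C=C/C#C[Si](C)(C)C)[C@@H](C)C(=O)OC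
F6 | step 19 | (6R,7S)-epoxide methyl ester | C=C[C@H](OC(C)=O)[C@@]1(C)C=C[C@@H](OC(C)=O)[C@@](C)(O)[C@@H]1[C@H](OC(C)=O)[C@@](O)([C@H]2O[C@@H]2C#C[Si](C)(C)C)[C@@H](C)C(=O)OC
F7 | step 19 | (6S,7R)-chlorohydrin methyl ester | C=C[C@H](OC(C)=O)[C@@]1(C)C=C[C@@H](OC(C)=O)[C@@](C)(O)[C@@H]1[C@H](OC(C)=O)[C@@](O)([C@@H](O)[C@@H](Cl)C#C[Si](C)(C)C)[C@@H](C)C(=O)OC
F0 | step 24 | none | none
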